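Retrosynthetic overview
1. Target ⇒ 8,11-dihydroxyguai-4-en-3-one by two late acylations: the methacrylate on the secondary 8-OH first, the acetate on the tertiary 11-OH last.
2. Cyclopentenone (second ring) ⇒ intramolecular aldol condensation of a 2-(2-oxobutyl)cycloheptanone. The oxobutyl arm is carried as a but-2-ynyl group.
3. Cycloheptanone (first ring) ⇒ Dieckmann condensation and decarboxylation of an open-chain diester (C5–C6 bond). Both ester carbons travel as terminal alkenes and the 8,11-diol as an acetonide.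
4. Key C7–C8 bond ⇒ intermolecular Evans syn aldol of an N-pent-4-enoyl oxazolidinone with a C8 aldehyde (sets C7 and C8). C11 ⇒ ester + 2 MeMgBr.
5. C8 aldehyde ⇒ trans-alkylated (S)-4-methyl-δ-valerolactone ⇒ enzymatic desymmetrisation of dimethyl 3-methylglutarate (sets C10, which then controls C1).

Assumption: the SMILES is taken at face value, which gives (1R,7S,8R,10S) in guaiane numbering (C1 ring-fusion CH, C2 CH2, C3 C=O, C4 =C(CH3), C5 =C ring fusion, C6 CH2, C7, C8, C9 CH2, C10 CH(CH3), C11 CMe2O); this numbering is used for all intermediates, and C6′ is the extra carbon on C6 that leaves as CO2 in step 16.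

Step 1
Reactants: 1 dimethyl 3-methylpentanedioate
Product: 2 (3R)-5-methoxy-3-methyl-5-oxopentanoic acid
Conditions: pig liver esterase, 0.1 M phosphate buffer pH 7–MeOH 4:1, −10 °C, pH held at 7 with 1 M NaOH; then HCl to pH 2
Reagents that add atoms: water, O
Why: Enzymatic desymmetrisation (enantiotopos-selective ester hydrolysis) cleaves only one of the two enantiotopic ester groups of the prochiral diester and so sets C10 in about 95% ee, the residual antipode being removed as a diastereomer after step 8.

Step 2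
Reactants: 2 (3R)-5-methoxy-3-methyl-5-oxopentanoic acid
Product: 4 (4S)-4-methyloxan-2-one, via hydroxy acid 3 (not isolated)
Conditions: LiOH (1.0 equiv), MeOH, evaporate to the dry carboxylate; LiBH4 (1.5 equiv), THF, 0 °C → rt; 2 M HCl, then TsOH (cat.), CH2Cl2, rt
Reagents that add atoms: none
Why: Chemoselective borohydride reduction followed by lactonisation works because LiBH4 reduces the methyl ester but not the carboxylate, so the former acid carbon becomes C5 and the former ester carbon becomes C8, while C10 is untouched and changes its label from R to S only through CIP ranking.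

Step 3
Reactants: 4 (4S)-4-methyloxan-2-one; 5 1-bromobut-2-yne
Product: 7 (3R,4S)-3-(but-2-yn-1-yl)-4-methyloxan-2-one, via lithium enolate 6 (not isolated)
Conditions: LiN(i-Pr)2 (1.05 equiv), THF, −78 °C; DMPU, 5 (1.2 equiv), −78 → −40 °C
Reagents that add atoms: 1-bromobut-2-yne (5), CC#CCBr
Why: Lactone enolate alkylation (SN2 on a reactive propargylic bromide) occurs on the face of the half-chair enolate opposite the neighbouring C10 methyl group, giving the trans-3,4-disubstituted lactone and so setting C1 as R, with the internal alkyne serving as a base-stable mask of the 2-oxobutyl arm.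

Step 4
Reactants: 7 (3R,4S)-3-(but-2-yn-1-yl)-4-methyloxan-2-one
Product: 8 (3R,4S)-3-(but-2-yn-1-yl)-4-methyloxan-2-ol (lactol; anomer mixture)
Conditions: i-Bu2AlH (1.1 equiv), CH2Cl2, −78 °C; aq. potassium sodium tartrate
Reagents that add atoms: none
Why: Partial hydride reduction of a lactone stops at the lactol because the tetrahedral aluminium hemiacetal is stable at −78 °C, and the new anomeric centre is inconsequential since it is destroyed in step 5.

Step 5
Reactants: 8 (3R,4S)-3-(but-2-yn-1-yl)-4-methyloxan-2-ol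
Product: 10 (3S,4S)-4-ethenyl-3-methyloct-6-yn-1-ol, via hydroxy aldehyde 9 (not isolated)
Conditions: Ph3PCH3Br (3.0 equiv), KOt-Bu (2.9 equiv), THF, 0 °C; then 8, 0 °C → rt
Reagents that add atoms: methyltriphenylphosphonium bromide, C[P+](c1ccccc1)(c1ccccc1)c1ccccc1.[Br-]
Why: Wittig methylenation of the ring-opened tautomer turns C5 into a vinyl group that will survive the later Grignard step and frees the C8 hydroxyl, no stereocentre being formed (the C1 label changes from R to S only through CIP ranking).

Step 6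
Reactants: 10 (3S,4S)-4-ethenyl-3-methyloct-6-yn-1-ol
Product: 11 (3S,4S)-4-ethenyl-3-methyloct-6-ynal
Conditions: TEMPO (10 mol %), PhI(OAc)2 (1.1 equiv), CH2Cl2, rt
Reagents that add atoms: none
Why: Oxoammonium (TEMPO) oxidation of a primary alcohol stops cleanly at the aldehyde, leaves alkene and alkyne alone, and cannot epimerise anything because the nearest stereocentre is β to the new carbonyl.

Step 7
Reactants: 12 (4S)-4-benzyl-1,3-oxazolidin-2-one; 13 pent-4-enoyl chloride
Product: 15 (4S)-4-benzyl-3-(pent-4-enoyl)-1,3-oxazolidin-2-one, via lithiated oxazolidinone 14 (not isolated)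
Conditions: n-BuLi (1.0 equiv), THF, −78 °C; 13 (1.1 equiv), −78 → 0 °C
Reagents that add atoms: pent-4-enoyl chloride (13), C=CCCC(=O)Cl
Why: N-acylation of the lithiated carbamate by an acid chloride is fast and clean and does not touch the auxiliary stereocentre.

Step 8
Reactants: 15 (4S)-4-benzyl-3-(pent-4-enoyl)-1,3-oxazolidin-2-one; 11 (3S,4S)-4-ethenyl-3-methyloct-6-ynal
Product: 18 (4S)-4-benzyl-3-[(2S,3R,5S,6S)-6-ethenyl-3-hydroxy-5-methyl-2-(prop-2-en-1-yl)dec-8-ynoyl]-1,3-oxazolidin-2-one, via boron enolate 16 (not isolated), via boron aldolate 17 (not isolated)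
Conditions: Bu2BOTf (1.15 equiv), Et3N (1.3 equiv), CH2Cl2, −78 → 0 °C; 11 (0.9 equiv), −78 → 0 °C; pH 7 buffer, MeOH, 30% H2O2, 0 °C
Reagents that add atoms: none
Why: In this fragment-uniting Evans syn aldol, soft enolisation gives only the Z boron enolate, which adds through a closed Zimmerman–Traxler chair with the benzyl group blocking one face, so the C7–C8 bond forms as (7S,8R) in better than 95:5 selectivity regardless of the remote C10 centre, and the syn relationship becomes the cis C7/C8 substitution of the seven-membered ring.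

Step 9
Reactants: 18 aldol adduct
Product: 19 methyl (2S,3R,5S,6S)-6-ethenyl-3-hydroxy-5-methyl-2-(prop-2-en-1-yl)dec-8-ynoate
Conditions: NaOMe (1.1 equiv), MeOH–CH2Cl2, −15 °C, 20 min; AcOH quench
Reagents that add atoms: sodium methoxide, C[O-].[Na+]
Why: Methanolysis (transesterification) of the imide takes place at the more electrophilic exocyclic carbonyl, and the low temperature and short time prevent retro-aldol cleavage and C7 epimerisation while the auxiliary is recovered.

Step 10
Reactants: 19 methyl ester; 20 methylmagnesium bromide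
Product: 22 (3S,4R,6S,7S)-7-ethenyl-2,6-dimethyl-3-(prop-2-en-1-yl)undec-9-yne-2,4-diol, via methyl ketone 21 (not isolated)
Conditions: MeMgBr (5 equiv), THF, 0 °C → rt; aq. NH4Cl
Reagents that add atoms: methylmagnesium bromide (20), C[Mg]Br
Why: Double Grignard addition to the ester (the intermediate ketone reacts faster than the ester) builds the C11 carbinol with both methyl groups after the first equivalent has deprotonated the 8-OH, and vinyl, allyl and internal alkyne are inert, which is why C5 and C6′ are carried as alkenes here; no stereocentre is formed.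

Step 11
Reactants: 22 diol
Product: 23 (5S,6R)-6-[(2S,3S)-3-ethenyl-2-methylhept-5-yn-1-yl]-2,2,4,4-tetramethyl-5-(prop-2-en-1-yl)-1,3-dioxane
Conditions: Me2C(OMe)2 (5 equiv), PPTS (10 mol %), CH2Cl2, rt
Reagents that add atoms: 2,2-dimethoxypropane, COC(C)(C)OC
Why: Acid-catalysed transacetalisation ties the 1,3-diol into a six-membered acetonide that protects both hydroxyls in one operation, withstands all the basic and oxidative steps ahead, and holds the C6 and C9 chains cis and close together.

Step 12
Reactants: 23 acetonide diene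
Product: 25 (2R,3S)-2-(but-2-yn-1-yl)-3-methyl-4-[(4R,5S)-2,2,6,6-tetramethyl-5-(2-oxoethyl)-1,3-dioxan-4-yl]butanal, via tetraol 24 (not isolated)
Conditions: OsO4 (4 mol %), NaIO4 (8 equiv), 2,6-lutidine (4 equiv), dioxane–H2O 3:1, rt
Reagents that add atoms: osmium tetroxide, O=[Os](=O)(=O)=O; sodium periodate, [Na+].[O-]I(=O)(=O)=O
Why: Lemieux–Johnson oxidation dihydroxylates and cleaves both monosubstituted alkenes to the C5 and C6′ aldehydes, the dialkyl alkyne reacting far more slowly with OsO4 and the lutidine buffer suppressing side reactions; no stereocentre is formed.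

Step 13
Reactants: 25 dialdehyde
Product: 26 (2R,3S)-2-(but-2-yn-1-yl)-4-[(4R,5S)-5-(carboxymethyl)-2,2,6,6-tetramethyl-1,3-dioxan-4-yl]-3-methylbutanoic acid
Conditions: NaClO2 (6 equiv), NaH2PO4 (6 equiv), 2-methylbut-2-ene (excess), t-BuOH–H2O, 0 °C → rt
Reagents that add atoms: sodium chlorite, [Na+].[O-]Cl=O
Why: Pinnick oxidation converts both aldehydes into acids at pH about 4, which spares alkyne and acetonide, with the alkene scavenger removing hypochlorous acid.

Step 14
Reactants: 26 diacid
Product: 27 methyl (2R,3S)-2-(but-2-yn-1-yl)-4-[(4R,5S)-5-(2-methoxy-2-oxoethyl)-2,2,6,6-tetramethyl-1,3-dioxan-4-yl]-3-methylbutanoate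
Conditions: TMSCHN2 (2.5 equiv), toluene–MeOH 4:1, 0 °C
Reagents that add atoms: (trimethylsilyl)diazomethane, C[Si](C)(C)C=[N+]=[N-]
Why: Diazoalkane O-methylation esterifies hindered and unhindered acids alike under neutral conditions that leave the acid-labile acetonide intact.

Step 15
Reactants: 27 diester
Product: 29 bicyclic β-keto ester (C5 ketone; CO2Me on C6; but-2-ynyl on C1 trans to the C10 methyl; C7/C8 cis-fused tetramethyl-1,3-dioxane; C6 epimers plus enol), via potassium enolate 28 (not isolated)
Conditions: KOt-Bu (2.5 equiv), THF, slow addition of 27 (final 5 mM), 0 °C → rt; AcOH quench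
Reagents that add atoms: none
Why: Under the equilibrating conditions of this Dieckmann condensation only attack of the C6 ester enolate on the C5 ester gives a β-keto ester that keeps an acidic hydrogen and is drained off as its stable enolate, the alternative closure through tertiary C1 being reversible, and the cis chains on the dioxane keep the two ends close so that the seven-membered ring forms at high dilution.

Step 16
Reactants: 29 bicyclic β-keto ester
Product: 30 acetonide-protected (1R,7S,8R,10S)-1-(but-2-ynyl)-10-methylcycloheptan-5-one (guaiane numbering)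
Conditions: LiCl (5 equiv), H2O (5 equiv), DMSO, 140 °C
Reagents that add atoms: none
Why: Krapcho dealkoxycarbonylation removes the C6′ ester under essentially neutral conditions (chloride demethylation, loss of CO2, protonation at C6), which acetonide and alkyne tolerate.

Step 17
Reactants: 30 alkynyl cycloheptanone
Product: 31 acetonide-protected (1R,7S,8R,10S)-10-methyl-1-(2-oxobutyl)cycloheptan-5-one (guaiane numbering)
Conditions: NaAuCl4·2H2O (5 mol %), EtOH–H2O 5:1, rt → 40 °C
Reagents that add atoms: water, O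
Why: In this gold-catalysed alkyne hydration with neighbouring-group participation the C5 ketone oxygen attacks the activated triple bond at C3 in a 5-exo-dig sense, so water ends up at C3 and the 1,4-diketone rather than the 1,5-isomer is formed under nearly neutral conditions.

Step 18
Reactants: 31 1,4-diketone
Product: 33 8,11-O-isopropylidene-(1R,7S,8R,10S)-8,11-dihydroxyguai-4-en-3-one, via ring aldol 32 (not isolated)
Conditions: KOH (0.5 M), EtOH, 60 °C, argon
Reagents that add atoms: none
Why: In this intramolecular aldol condensation the C4 enolate of the ethyl ketone adds to the C5 ring ketone and loss of water gives the tetrasubstituted conjugated cyclopentenone as the thermodynamic sink (the bridged C6-to-C3 aldol cannot dehydrate and reverts), while enolisable C1 settles in the arrangement already installed in step 3, with the C1–C2 bond and the C10 methyl group trans and pseudo-equatorial.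

Step 19
Reactants: 33 enone acetonide
Product: 34 (5S,6R,8S,8aR)-6-hydroxy-5-(2-hydroxypropan-2-yl)-3,8-dimethyl-4,5,6,7,8,8a-hexahydroazulen-2(1H)-one
Conditions: AcOH–H2O–THF 3:1:1, 40 °C
Reagents that add atoms: none
Why: Mild acetal hydrolysis cleaves the strained tetramethyl-dioxane readily, and these conditions neither dehydrate the tertiary alcohol nor enolise the enone.

Step 20
Reactants: 34 diol; 35 methacrylic anhydride
Product: 36 (5S,6R,8S,8aR)-5-(2-hydroxypropan-2-yl)-3,8-dimethyl-2-oxo-1,2,4,5,6,7,8,8a-octahydroazulen-6-yl 2-methylprop-2-enoate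
Conditions: 35 (1.5 equiv), Et3N (2 equiv), DMAP (0.2 equiv), BHT (trace), CH2Cl2, 0 °C → rt
Reagents that add atoms: methacrylic anhydride (35), C=C(C)C(=O)OC(=O)C(C)=C
Why: DMAP-catalysed acylation is chemoselective for the secondary 8-OH because the tertiary 11-OH is far slower at room temperature, and putting the methacrylate on first avoids any stage in which an 11-acetate could migrate to a free 8-OH.

Step 21
Reactants: 36 8-methacrylate; 37 acetic anhydride
Product: 38 (5S,6R,8S,8aR)-5-(2-acetyloxypropan-2-yl)-3,8-dimethyl-2-oxo-1,2,4,5,6,7,8,8a-octahydroazulen-6-yl 2-methylprop-2-enoate (target)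
Conditions: Ac2O (10 equiv), DMAP (2 equiv), Et3N (10 equiv), BHT (trace), CH2Cl2, 35 °C, 48 h
Reagents that add atoms: acetic anhydride (37), CC(=O)OC(C)=O
Why: Steglich-type acetylation through the N-acetylpyridinium ion is the standard way to esterify tertiary alcohols without ionising them, and the methacrylate, the enone and all four stereocentres are inert to these mildly basic conditions.

Compound list
1 | dimethyl 3-methylpentanedioate | COC(=O)CC(C)CC(=O)OC | starting material
2 | (3R)-5-methoxy-3-methyl-5-oxopentanoic acid | COC(=O)C[C@H](C)CC(=O)O | intermediate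
3 | (3S)-5-hydroxy-3-methylpentanoic acid (not isolated) | OCC[C@H](C)CC(=O)O | intermediate
4 | (4S)-4-methyloxan-2-one | O=C1C[C@@H](C)CCO1 | intermediate
5 | 1-bromobut-2-yne | CC#CCBr | starting material
6 | lithium enolate of 4 (not isolated) | [Li+].[O-]C1=C[C@@H](C)CCO1 | intermediate
7 | (3R,4S)-3-(but-2-yn-1-yl)-4-methyloxan-2-one (trans) | O=C1OCC[C@H](C)[C@H]1CC#CC | intermediate
8 | (3R,4S)-3-(but-2-yn-1-yl)-4-methyloxan-2-ol (anomer mixture) | OC1OCC[C@H](C)[C@H]1CC#CC | intermediate
9 | (2R,3S)-2-(but-2-yn-1-yl)-5-hydroxy-3-methylpentanal (open form of 8, not isolated) | OCC[C@H](C)[C@H](C=O)CC#CC | intermediate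
10 | (3S,4S)-4-ethenyl-3-methyloct-6-yn-1-ol | OCC[C@H](C)[C@H](C=C)CC#CC | intermediate
11 | (3S,4S)-4-ethenyl-3-methyloct-6-ynal | O=CC[C@H](C)[C@H](C=C)CC#CC | intermediate
12 | (4S)-4-benzyl-1,3-oxazolidin-2-one | O=C1N[C@@H](Cc2ccccc2)CO1 | starting material
13 | pent-4-enoyl chloride | C=CCCC(=O)Cl | starting material
14 | lithium salt of 12 (not isolated) | [Li+].O=C1[N-][C@@H](Cc2ccccc2)CO1 | intermediate
15 | (4S)-4-benzyl-3-(pent-4-enoyl)-1,3-oxazolidin-2-one | C=CCCC(=O)N1C(=O)OC[C@@H]1Cc2ccccc2 | intermediate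
16 | (Z)-dibutylboron enolate of 15 (not isolated) | C=CC/C=C(\OB(CCCC)CCCC)N1C(=O)OC[C@@H]1Cc2ccccc2 | intermediate
17 | O-dibutylboryl aldolate of 18 (not isolated) | C=CC[C@@H]([C@H](OB(CCCC)CCCC)C[C@H](C)[C@H](C=C)CC#CC)C(=O)N1C(=O)OC[C@@H]1Cc2ccccc2 | intermediate
18 | (4S)-4-benzyl-3-[(2S,3R,5S,6S)-6-ethenyl-3-hydroxy-5-methyl-2-(prop-2-en-1-yl)dec-8-ynoyl]-1,3-oxazolidin-2-one | C=CC[C@@H]([C@H](O)C[C@H](C)[C@H](C=C)CC#CC)C(=O)N1C(=O)OC[C@@H]1Cc2ccccc2 | intermediate
19 | methyl (2S,3R,5S,6S)-6-ethenyl-3-hydroxy-5-methyl-2-(prop-2-en-1-yl)dec-8-ynoate | C=CC[C@@H]([C@H](O)C[C@H](C)[C@H](C=C)CC#CC)C(=O)OC | intermediate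
20 | methylmagnesium bromide | C[Mg]Br | starting material
21 | (3S,4R,6S,7S)-7-ethenyl-4-hydroxy-6-methyl-3-(prop-2-en-1-yl)undec-9-yn-2-one (not isolated) | C=CC[C@@H]([C@H](O)C[C@H](C)[C@H](C=C)CC#CC)C(C)=O | intermediate
22 | (3S,4R,6S,7S)-7-ethenyl-2,6-dimethyl-3-(prop-2-en-1-yl)undec-9-yne-2,4-diol | C=CC[C@@H]([C@H](O)C[C@H](C)[C@H](C=C)CC#CC)C(C)(C)O | intermediate
23 | (5S,6R)-6-[(2S,3S)-3-ethenyl-2-methylhept-5-yn-1-yl]-2,2,4,4-tetramethyl-5-(prop-2-en-1-yl)-1,3-dioxane | C=CC[C@H]1[C@@H](C[C@H](C)[C@H](C=C)CC#CC)OC(C)(C)OC1(C)C | intermediate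
24 | tetraol from dihydroxylation of both terminal alkenes of 23 (diol epimers, not isolated) | OCC(O)C[C@H]1[C@@H](C[C@H](C)[C@H](C(O)CO)CC#CC)OC(C)(C)OC1(C)C | intermediate
25 | (2R,3S)-2-(but-2-yn-1-yl)-3-methyl-4-[(4R,5S)-2,2,6,6-tetramethyl-5-(2-oxoethyl)-1,3-dioxan-4-yl]butanal | O=CC[C@H]1[C@@H](C[C@H](C)[C@H](C=O)CC#CC)OC(C)(C)OC1(C)C | intermediate
26 | (2R,3S)-2-(but-2-yn-1-yl)-4-[(4R,5S)-5-(carboxymethyl)-2,2,6,6-tetramethyl-1,3-dioxan-4-yl]-3-methylbutanoic acid | OC(=O)C[C@H]1[C@@H](C[C@H](C)[C@H](C(=O)O)CC#CC)OC(C)(C)OC1(C)C | intermediate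
27 | methyl (2R,3S)-2-(but-2-yn-1-yl)-4-[(4R,5S)-5-(2-methoxy-2-oxoethyl)-2,2,6,6-tetramethyl-1,3-dioxan-4-yl]-3-methylbutanoate | COC(=O)C[C@H]1[C@@H](C[C@H](C)[C@H](C(=O)OC)CC#CC)OC(C)(C)OC1(C)C | intermediate
28 | potassium enolate of 29 (not isolated) | [K+].COC(=O)C1=C([O-])[C@H](CC#CC)[C@@H](C)C[C@H]2OC(C)(C)OC(C)(C)[C@@H]12 | intermediate
29 | bicyclic β-keto ester: cycloheptanone (C5=O) with CO2Me on C6, but-2-ynyl on C1, methyl on C10, cis-fused at C7/C8 to a 2,2,4,4-tetramethyl-1,3-dioxane; (1R,7S,8R,10S), C6 epimers/enol | COC(=O)C1C(=O)[C@H](CC#CC)[C@@H](C)C[C@H]2OC(C)(C)OC(C)(C)[C@@H]12 | intermediate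
30 | as 29 without the ester: acetonide-protected (1R,7S,8R,10S)-1-(but-2-ynyl)-10-methylcycloheptan-5-one | O=C1[C@H](CC#CC)[C@@H](C)C[C@H]2OC(C)(C)OC(C)(C)[C@H]2C1 | intermediate
31 | acetonide-protected (1R,7S,8R,10S)-10-methyl-1-(2-oxobutyl)cycloheptan-5-one | O=C1[C@H](CC(=O)CC)[C@@H](C)C[C@H]2OC(C)(C)OC(C)(C)[C@H]2C1 | intermediate
32 | tricyclic β-hydroxy ketone (5-hydroxyguaian-3-one acetonide, C4/C5 epimers, not isolated) | CC1C(=O)C[C@@H]2[C@@H](C)C[C@H]3OC(C)(C)OC(C)(C)[C@H]3CC12O | intermediate
33 | 8,11-O-isopropylidene-(1R,7S,8R,10S)-8,11-dihydroxyguai-4-en-3-one | CC1(C)O[C@@H]2C[C@H](C)[C@H]3CC(=O)C(C)=C3C[C@@H]2C(C)(C)O1 | intermediate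
34 | (5S,6R,8S,8aR)-6-hydroxy-5-(2-hydroxypropan-2-yl)-3,8-dimethyl-4,5,6,7,8,8a-hexahydroazulen-2(1H)-one | O[C@@H]1C[C@H](C)[C@H]2CC(=O)C(C)=C2C[C@@H]1C(C)(C)O | intermediate
35 | methacrylic anhydride | C=C(C)C(=O)OC(=O)C(C)=C | starting material
36 | (5S,6R,8S,8aR)-5-(2-hydroxypropan-2-yl)-3,8-dimethyl-2-oxo-1,2,4,5,6,7,8,8a-octahydroazulen-6-yl 2-methylprop-2-enoate | C=C(C)C(=O)O[C@@H]1C[C@H](C)[C@H]2CC(=O)C(C)=C2C[C@@H]1C(C)(C)O | intermediate
37 | acetic anhydride | CC(=O)OC(C)=O | starting material
38 | (5S,6R,8S,8aR)-5-(2-acetyloxypropan-2-yl)-3,8-dimethyl-2-oxo-1,2,4,5,6,7,8,8a-octahydroazulen-6-yl 2-methylprop-2-enoate | C=C(C)C(=O)O[C@@H]1C[C@H](C)[C@H]2CC(=O)C(C)=C2C[C@@H]1C(C)(C)OC(C)=O | target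

Total step count: 21. Longest linear sequence: 20 steps (steps 1–6 and 8–21, from 1). Step 7 lies on the short branch.

Steps most likely to fail

Step 15 (Dieckmann closure of a seven-membered ring onto an α-branched ester). The electrophilic ester is hindered, and oligomerisation or simple recovery of 27 are the likely failures. The fallback closes the same C5–C6 bond by an aldol addition instead of a Claisen-type acylation. It sets out from dialdehyde 25. Amine catalysis (L-proline, 30 mol %, DMSO, rt) activates only the unhindered C6 acetaldehyde terminus, which adds to the much more electrophilic C5 aldehyde to give the cyclic β-hydroxy aldehyde F1. Pinnick oxidation gives the β-hydroxy acid F2, and TMSCHN2 gives the β-hydroxy ester F3. Dess–Martin oxidation of the C5 carbinol then delivers β-keto ester 29, where the route is rejoined.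

Step 18 (ring closure with C1 under thermodynamic control). If the rigid cis-fused dioxane shifts the C1 equilibrium or the reaction stalls at 32, the fallback changes the species that is cyclised and equilibrated. It sets out from diketone 31. The acetonide is hydrolysed first (AcOH–H2O–THF, 40 °C) to the dihydroxy diketone F4. The aldol condensation is then run on this conformationally free diol (K2CO3 or dilute KOH, MeOH, 40 °C), so that C1 equilibrates within the unconstrained hydroazulenone framework. This gives diol 34 directly, where the route is rejoined. A minor C1 epimer can be separated at this polar stage and resubmitted to base.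

Step 21 (acetylation of the hindered tertiary alcohol next to a polymerisable ester). If the reaction is too slow for the methacrylate to survive, the fallback reverses the order of the two acylations. It sets out from diol 34. TESCl and imidazole (CH2Cl2, 0 °C) silylate only the secondary alcohol to give the 8-O-triethylsilyl ether F5. Forcing acetylation (Ac2O, DMAP, Et3N, ClCH2CH2Cl, 60 °C) gives the silyl ether 11-acetate F6. Acidic desilylation (AcOH–THF–H2O, rt) is chosen because base would trigger an 11-to-8 acetyl shift, and it gives the 8-hydroxy 11-acetate F7. Immediate acylation with methacrylic anhydride and DMAP at 0 °C gives target 38.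

Further compounds
F1 | step 15 | cyclic β-hydroxy aldehyde (as 29 with C5–OH and C6–CHO; C5/C6 epimers) | O=CC1C(O)[C@H](CC#CC)[C@@H](C)C[C@H]2OC(C)(C)OC(C)(C)[C@@H]12
F2 | step 15 | cyclic β-hydroxy acid (as 29 with C5–OH and C6–CO2H) | OC(=O)C1C(O)[C@H](CC#CC)[C@@H](C)C[C@H]2OC(C)(C)OC(C)(C)[C@@H]12
F3 | step 15 | cyclic β-hydroxy methyl ester (as 29 with C5–OH) | COC(=O)C1C(O)[C@H](CC#CC)[C@@H](C)C[C@H]2OC(C)(C)OC(C)(C)[C@@H]12
F4 | step 18 | (1R,7S,8R,10S)-8-hydroxy-7-(2-hydroxypropan-2-yl)-10-methyl-1-(2-oxobutyl)cycloheptan-5-one (guaiane numbering) | O=C1[C@H](CC(=O)CC)[C@@H](C)C[C@@H](O)[C@H](C1)C(C)(C)O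
F5 | step 21 | 8-O-triethylsilyl ether of 34 | CC[Si](CC)(CC)O[C@@H]1C[C@H](C)[C@H]2CC(=O)C(C)=C2C[C@@H]1C(C)(C)O
F6 | step 21 | 8-O-triethylsilyl ether 11-acetate of 34 | CC[Si](CC)(CC)O[C@@H]1C[C@H](C)[C@H]2CC(=O)C(C)=C2C[C@@H]1C(C)(C)OC(C)=O
F7 | step 21 | 11-acetate of 34 (free 8-OH) | O[C@@H]1C[C@H](C)[C@H]2CC(=O)C(C)=C2C[C@@H]1C(C)(C)OC(C)=O
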